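**Plan**
- Cuts (benzofuran numbering): first the C5–allyl bond (retro-Cope, allyl back to C3a). Then the O1–C2 ether of ring A is traded for a C7–C2 bond, which recasts the hydrobenzofuranone as a bicyclo[3.2.1]oct-3-ene-2,8-dione. That is cut at C3–C3a and C2–C7 into a p-quinone monoketal and (Z)-isoelemicin.
- Enabling feature: O1 sits on C7a, the enol end of the C7a=C7–C6=O vinylogous ester (a masked C7a/C6 β-diketone), and C2 is a 3,4,5-trimethoxybenzylic carbon. A C7–C2 bond is therefore benzylic and flanked by both carbonyls, so acid can break it and re-form it on oxygen.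
- Forward order: Claisen allylation and oxidative ketalisation; the cationic [5+2] addition builds carbocycle B together with the C3–C2 bridge; the acid shift closes dihydrofuran ring A; a Cope shift takes the allyl group from C3a to C5.
- Stereochemistry: C3/C3a arise in the cycloaddition (Z alkene, aryl endo, hence methyl endo and trans to allyl). The absolute sense comes from resolution of the cycloadduct. C2 settles trans to the C3 methyl by reversible ionisation. C5 is set by suprafacial transfer from C3a.

Key step: step 7

Assumption: the cationic [5+2] addition is taken to follow its usual aryl-endo topology with retention of alkene geometry; the Z propenylarene is used because that topology then places the C6 methyl group endo, trans to the bridgehead allyl group.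

**Step 1**
Reactants: 1 2,3,4-trimethoxyphenol; 2 allyl bromide
Product: 3 1-(allyloxy)-2,3,4-trimethoxybenzene
Conditions: K2CO3, acetone, reflux
Reagents that add atoms: allyl bromide (2), C=CCBr
Why: Williamson ether synthesis; the phenoxide should be alkylated on oxygen by the primary allylic bromide under carbonate conditions.

**Step 2**
Reactants: 3 1-(allyloxy)-2,3,4-trimethoxybenzene
Product: 4 6-allyl-2,3,4-trimethoxyphenol
Conditions: N,N-diethylaniline, 190 °C
Reagents that add atoms: none
Why: Aromatic Claisen rearrangement; the [3,3] shift can only end at C6, the single free ortho position, and tautomerisation restores the phenol.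

**Step 3**
Reactants: 4 6-allyl-2,3,4-trimethoxyphenol
Product: 5 2-allyl-4,4,5,6-tetramethoxycyclohexa-2,5-dien-1-one
Conditions: PhI(OAc)2, MeOH, 0 °C
Reagents that add atoms: methanol, CO
Why: Oxidative dearomatisation of a para-methoxyphenol by a hypervalent iodine diacetate; methanol should add to the methoxy-bearing para carbon of the phenoxenium ion and give the p-quinone monoketal.

**Step 4**
Reactants: 6 (3,4,5-trimethoxyphenyl)boronic acid; 7 (Z)-1-bromoprop-1-ene
Product: 8 (Z)-isoelemicin, (Z)-1,2,3-trimethoxy-5-(prop-1-en-1-yl)benzene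
Conditions: Pd(PPh3)4 (cat.), Na2CO3, DME/H2O, 70 °C, sealed vessel
Reagents that add atoms: none
Why: Suzuki–Miyaura coupling; oxidative addition of the alkenyl bromide to zerovalent palladium and reductive elimination both go with retention, so the Z geometry of 7 should be carried into 8.

**Step 5**
Reactants: 5 2-allyl-4,4,5,6-tetramethoxycyclohexa-2,5-dien-1-one; 8 (Z)-isoelemicin
Product: 9 rac-(1R,5S,6R,7R)-5-allyl-1,3-dimethoxy-6-methyl-7-(3,4,5-trimethoxyphenyl)bicyclo[3.2.1]oct-3-ene-2,8-dione (6-endo-methyl, 7-endo-aryl, racemate)
Conditions: TMSOTf (0.2 equiv), 2,6-di-tert-butyl-4-methylpyridine (0.3 equiv), CH2Cl2, −78 °C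
Reagents that add atoms: none
Why: Cationic (perezone-type) [5+2] cycloaddition of a quinone monoketal with a propenylarene: loss of methoxide gives the 4-methoxyphenoxenium (2-oxidopentadienyl) cation, its allyl-bearing terminus is attacked by the methyl-bearing alkene carbon, its methoxy-bearing terminus captures the benzylic cation in an aryl-endo arrangement that keeps the Z geometry (methyl and aryl both endo), and the bicyclic oxocarbenium ion then hands its O-methyl group to the released methoxy group (dimethyl ether), leaving the 2,8-dione and regenerating the silyl triflate.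

**Step 6**
Reactants: 9 racemic cycloadduct
Product: 10 (1R,5S,6R,7R)-5-allyl-1,3-dimethoxy-6-methyl-7-(3,4,5-trimethoxyphenyl)bicyclo[3.2.1]oct-3-ene-2,8-dione
Conditions: preparative HPLC, amylose tris(3,5-dimethylphenylcarbamate) on silica, hexane/2-propanol
Reagents that add atoms: none
Why: Chromatographic resolution on a chiral stationary phase, which should separate the enantiomers of this rigid diketone; the (1R,5S,6R,7R) enantiomer, to be assigned by anomalous-dispersion X-ray analysis or electronic circular dichroism, is carried on and its antipode is set aside.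

**Step 7**
Reactants: 10 (1R,5S,6R,7R)-cycloadduct
Product: 12 (2S,3S,3aS)-3a-allyl-5,7-dimethoxy-3-methyl-2-(3,4,5-trimethoxyphenyl)-3,3a-dihydrobenzofuran-6(2H)-one, via 2,3-cis-hydrobenzofuranone 11 (not isolated)
Conditions: TfOH (0.1 equiv), CH2Cl2, −20 to 0 °C
Reagents that add atoms: none
Why: Protonation of the bridging C8 carbonyl (bicyclooctane numbering) should trigger heterolysis of the C1–C7 bond, which is benzylic to the trimethoxyphenyl ring and α to both ketones, giving a trimethoxybenzyl cation and the enol of the 2-methoxy-1,3-diketone, whose C8 oxygen (the later O1 on C7a) recaptures the cation. The closest known reaction type is the acid-catalysed 1,3 carbon-to-oxygen benzyl shift that turns 7-aryl-bicyclo[3.2.1]oct-3-ene-2,8-diones into 2-aryl-hydrobenzofuranones. Ring A closes in a 5-exo-trig mode, O1 adding to the benzylic cation whose quinoid double bond lies outside the new ring. Least-motion capture is expected to return the aryl group first to the face it left (2,3-cis, 11); because the O1–C2 bond of the vinylogous ester can re-ionise under the same acid, C2 should equilibrate and the neighbouring C3 methyl group should steer it to the trans isomer 12, while C3 and C3a are never touched. The step needs oxygen rather than carbon recapture and must spare the 3a-allyl dienone: the conjugated vinylogous ester should be the more stable partner of the strained, non-enolisable bridged β-diketone, and catalytic acid at low temperature should be too mild for allyl 1,2-shifts.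

**Step 8**
Reactants: 12 (2S,3S,3aS)-3a-allyl hydrobenzofuranone
Product: 13 (2S,3S,5R)-5-allyl-5,7-dimethoxy-3-methyl-2-(3,4,5-trimethoxyphenyl)-3,5-dihydrobenzofuran-6(2H)-one (target, CNP0080458.1)
Conditions: toluene (degassed), 130 °C, sealed tube
Reagents that add atoms: none
Why: Cope rearrangement ([3,3] shift) of the 4-allylcyclohexa-2,5-dienone unit, a known reaction of 3a-allyl hydrobenzofuranones: the allyl terminus should bond to C5 on the face it occupies at C3a, so the C3a configuration is passed suprafacially to C5 (5R), driven by relief of the crowded ring-fusion centre and by the linear C4=C3a–C7a=C7–C6=O conjugation.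

**Compound list**
1 | 2,3,4-trimethoxyphenol | COc1ccc(O)c(OC)c1OC | starting material
2 | allyl bromide | C=CCBr | starting material
3 | 1-(allyloxy)-2,3,4-trimethoxybenzene | C=CCOc1ccc(OC)c(OC)c1OC | intermediate
4 | 6-allyl-2,3,4-trimethoxyphenol | C=CCc1cc(OC)c(OC)c(OC)c1O | intermediate
5 | 2-allyl-4,4,5,6-tetramethoxycyclohexa-2,5-dien-1-one | C=CCC1=CC(OC)(OC)C(OC)=C(OC)C1=O | intermediate
6 | (3,4,5-trimethoxyphenyl)boronic acid | COc1cc(B(O)O)cc(OC)c1OC | starting material
7 | (Z)-1-bromoprop-1-ene | C/C=C\Br | starting material
8 | (Z)-isoelemicin, (Z)-1,2,3-trimethoxy-5-(prop-1-en-1-yl)benzene | C/C=C\c1cc(OC)c(OC)c(OC)c1 | intermediate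
9 | rac-(1R,5S,6R,7R)-5-allyl-1,3-dimethoxy-6-methyl-7-(3,4,5-trimethoxyphenyl)bicyclo[3.2.1]oct-3-ene-2,8-dione (6-endo-methyl, 7-endo-aryl; racemate, the SMILES shows the enantiomer that is carried on) | C=CC[C@]12C=C(OC)C(=O)[C@](OC)(C1=O)[C@@H](c3cc(OC)c(OC)c(OC)c3)[C@H]2C | intermediate
10 | (1R,5S,6R,7R)-5-allyl-1,3-dimethoxy-6-methyl-7-(3,4,5-trimethoxyphenyl)bicyclo[3.2.1]oct-3-ene-2,8-dione (single enantiomer) | C=CC[C@]12C=C(OC)C(=O)[C@](OC)(C1=O)[C@@H](c3cc(OC)c(OC)c(OC)c3)[C@H]2C | intermediate
11 | (2R,3S,3aS)-3a-allyl-5,7-dimethoxy-3-methyl-2-(3,4,5-trimethoxyphenyl)-3,3a-dihydrobenzofuran-6(2H)-one (2,3-cis, allyl trans to methyl) | C=CC[C@]12C=C(OC)C(=O)C(OC)=C1O[C@@H](c3cc(OC)c(OC)c(OC)c3)[C@H]2C | intermediate (not isolated)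
12 | (2S,3S,3aS)-3a-allyl-5,7-dimethoxy-3-methyl-2-(3,4,5-trimethoxyphenyl)-3,3a-dihydrobenzofuran-6(2H)-one (2,3-trans, allyl trans to methyl) | C=CC[C@]12C=C(OC)C(=O)C(OC)=C1O[C@H](c3cc(OC)c(OC)c(OC)c3)[C@H]2C | intermediate
13 | (2S,3S,5R)-5-allyl-5,7-dimethoxy-3-methyl-2-(3,4,5-trimethoxyphenyl)-3,5-dihydrobenzofuran-6(2H)-one | C=CC[C@@]1(OC)C=C2C(=C(OC)C1=O)O[C@H](c1cc(OC)c(OC)c(OC)c1)[C@H]2C | target

**Step count**
Total: 8 steps. Longest linear sequence: 7 steps (1, 2, 3, 5, 6, 7, 8); step 4 is a one-step branch.

**Steps most likely to fail**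

Step 5. The second bond may form at the carbonyl oxygen instead of at the fully substituted, methoxy-bearing ring terminus, so that the carbocyclic adduct is bypassed. Acid may also isomerise or oligomerise the Z alkene before it is trapped. The fallback accepts oxygen capture. It sets out from 5 and 8: with a protic acid (TfOH cat., MeCN, 0 °C) the formal [3+2] addition should give the racemic 2,3-cis-hydrobenzofuranone F1 directly, with the same methyl/allyl relationship. F1 is resolved on the same chiral phase and comes back to the route at 11, which the acid of step 7 equilibrates to 12.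

Step 7. Inversion at the benzylic carbon may stay incomplete, or the acid needed for it may start a 1,2-shift of the 3a-allyl group with aromatisation of ring B. The fallback inverts C2 by substitution instead of ionisation. It sets out from 10, where a weaker acid (CF3CO2H, CH2Cl2, −40 °C) should stop the shift at the kinetic isomer 11. LiOH in aqueous THF should open the vinylogous ester of 11 by addition at C7a and loss of the benzylic alkoxide, leaving C2 untouched, to give the hydroxy enol-dione F2. Mitsunobu closure (PPh3, diisopropyl azodicarboxylate, THF, 0 °C) should then alkylate the C7a enol oxygen with inversion at C2 and come back to the route at 12.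

Step 8. The allyl group may migrate further: the product is a 6-allylcyclohexa-2,4-dienone and can pass by retro-Claisen rearrangement into an aryl allyl ether, or the Cope equilibrium may be incomplete. The fallback runs the [3,3] shift at the alcohol oxidation level, where no C6 carbonyl exists for a retro-Claisen step. It sets out from 12: Luche reduction (NaBH4, CeCl3·7H2O, MeOH, −78 °C) should give the dienol F3. Heating F3 in toluene with a trace of Et3N should give the 5-allyl dienol F4, now driven by the C4=C3a–C7a=C7 diene. Dess–Martin oxidation (NaHCO3, CH2Cl2) of the C6 alcohol comes back to the route at 13.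

**Further compounds**
F1 | step 5 | rac-(2R,3S,3aS)-3a-allyl-5,7-dimethoxy-3-methyl-2-(3,4,5-trimethoxyphenyl)-3,3a-dihydrobenzofuran-6(2H)-one (racemate of 11) | C=CC[C@]12C=C(OC)C(=O)C(OC)=C1O[C@@H](c3cc(OC)c(OC)c(OC)c3)[C@H]2C
F2 | step 7 | (4S)-4-allyl-3-hydroxy-4-[(1R,2S)-1-hydroxy-1-(3,4,5-trimethoxyphenyl)propan-2-yl]-2,6-dimethoxycyclohexa-2,5-dien-1-one | C=CC[C@@]1(C=C(OC)C(=O)C(OC)=C1O)[C@H](C)[C@@H](O)c1cc(OC)c(OC)c(OC)c1
F3 | step 8 | (2S,3S,3aS)-3a-allyl-5,7-dimethoxy-3-methyl-2-(3,4,5-trimethoxyphenyl)-2,3,3a,6-tetrahydrobenzofuran-6-ol (C6 epimers) | C=CC[C@]12C=C(OC)C(O)C(OC)=C1O[C@H](c3cc(OC)c(OC)c(OC)c3)[C@H]2C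
F4 | step 8 | (2S,3S,5R)-5-allyl-5,7-dimethoxy-3-methyl-2-(3,4,5-trimethoxyphenyl)-2,3,5,6-tetrahydrobenzofuran-6-ol (C6 epimers) | C=CC[C@@]1(OC)C=C2C(=C(OC)C1O)O[C@H](c1cc(OC)c(OC)c(OC)c1)[C@H]2C
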